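Assumption on locants: germacrane-type numbering is used throughout (ring C1–C10; C11, C12, C13 are the lactone carbons, with the lactone oxygen O6 on C6; C14 is the methyl on C10, C15 the methyl on C4; the angelate sits on O8). Read in this way the SMILES is the (3S,6S,7R,8R,10R)-1E,4Z isomer with a cis-fused lactone (H6 and H7 on the same face).

## The problem

The target is a germacranolide: a ten-membered carbocycle with an E-disubstituted C1=C2 olefin and a Z-trisubstituted C4=C5 olefin, and a cis-fused α-methylene-γ-butyrolactone across C6–C7. Closing a ten-membered ring that holds two olefins of fixed geometry is the first difficulty. The Z olefin is also flanked by two oxygenated carbons (C3, C6), so in an open chain it is a Z-enal or Z-hydroxy-enal system that isomerises or cyclises readily. The five stereocentres fall into two groups. C6, C7 and C8 are contiguous (O6, C11 and O8 on one face) and C6/C7 can be set together. C10 is quaternary and C3 is bis-allylic and remote, so C3 is best set last by the ring itself. The sensitive groups are the α-methylene lactone (Michael acceptor), the angelate (isomerises to tiglate with nucleophilic bases, reducible), the bis-allylic C3–OH and tertiary allylic C10–OH (ionise in acid), and a free O8 next to the lactone (translactonisation).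

The enabling feature is the unit C3–C4(C15)=C5–C6 with oxygen on C3 and O6 on C6. These five carbons and O6 are exactly the atoms of 3-methylfuran-2(5H)-one, whose 2-silyloxyfuran form is a flat aromatic ring that is nucleophilic at C6. On the other side of the C6–C7 bond, C7, C11 and C12 are the β-carbon, α-carbon and carbonyl carbon of an enal. One dearomatising C–C bond formation can therefore make the C6–C7 bond, set both stereocentres of the lactone fusion and hold the Z olefin in a five-membered ring until just before ring closure. The ring oxygen is then handed from C3 to C12.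

## Retrosynthesis

**29 ⇒ 28 ⇒ 27 ⇒ 26 (no C–C bond cut).** Target 29 is traced to dienone 28 by a hydride disconnection at C3, 28 to its silyl ether 27, and 27 to the pair of C3-epimeric alcohols 26. The configuration of a bis-allylic carbinol formed in a ten-membered transition state cannot be predicted, so it is not demanded of the ring closure. Both epimers of 26 converge on 27, and the ring (cis-lactone, two olefins) then directs the hydride. The forward reduction must be 1,2-selective and must spare the α-methylene lactone and the angelate.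

**26 ⇒ 25 (cut C2–C3).** The ring is opened to an E-alkenyl iodide at C2 and a Z-enal at C3 (Nozaki–Hiyama–Kishi ring closure). Against a cut at C6–C7 or at C1=C2, both olefin geometries are already in place and untouched by the ring closure, and the only new stereocentre is the one that is reset afterwards. Compound 25 is acyclic. The forward step needs insertion into the C–I bond in the presence of two esters and high dilution.

**25 ⇒ 24 ⇒ 21 (exchange of the acyl partner of O6).** Enal 25 comes from allylic alcohol 24. In 24 the O6–C12 lactone bond is cut and O6 is re-attached to C3, which gives butenolide acid 21. The Z geometry of C4=C5 is then part of a five-membered ring in 21 and in all its precursors, and the open Z-enal exists for one step only. The forward step must reduce the butenolide carbonyl (C3) to the alcohol level without touching the angelate or C12, and O6 must close onto C12.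

**21 ⇒ 20 ⇒ 18 (cut C11=C13, adjust C12).** The acid comes from aldehyde 20 and the exocyclic methylene from the α-carbon of the simpler aldehyde 18. This places the two steps that make the Michael acceptor after the C6–C7 bond formation. The forward steps are a Mannich reaction with elimination and a Pinnick oxidation.

**18 ⇒ 15 + 17 (cut C6–C7, key disconnection).** The bond between the lactone-fusion carbons is cut to enal 15 (electrophilic at C7) and silyloxyfuran 17 (nucleophilic at C6). The same bond is formed in the obvious ring closure, but here it is made between two small fragments under catalyst control. The product has two new stereocentres and a ring-locked Z olefin, and the precursors have neither. The forward reaction must give γ-attack of the furan, 1,4-addition, and the (6S,7R) pair.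

**17 ⇒ 16.** The silyloxyfuran is the O-silylated dienolate of commercial 3-methylfuran-2(5H)-one 16.

**15 ⇒ 14 ⇒ 11 + 12; 11 ⇒ 7 + 8 (cut O8–acyl, then C7–C8).** The angelate is put on at the fragment stage from angelic acid 12, where no other hydroxyl or sensitive group is present. Allylic alcohol 11 is cut at C7–C8 into aldehyde 7 and the three-carbon alkyne 8, which carries C7, C11 and C12. A reagent-controlled alkenyl addition sets C8 independently of C10.

**7 ⇒ 6 ⇒ 5 ⇒ 3 + 4; 3 ⇒ 1 (cut C9–C10).** The tertiary carbinol C10 is made by enantioselective allylation of iodoenone 3 with allylboronate 4. This ketone already holds C14, C10 and the E-iodoalkene C1=C2. Compound 3 comes from butynone 1. The allyl group supplies C9 and C8, and its terminal carbon is cleaved off.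

## Roads not taken

Alternative 1: cut C6–C7 in the ring (the most obvious cut, and the biogenetic ring-closure bond). The forward key step is an intramolecular Nozaki–Hiyama–Kishi or Barbier allylation of the Z-enal in bromo ester A1, followed by lactonisation, which closes the ring and forms the cis-lactone together. The chosen plan is better on three counts. In A1 the Z-α-methyl enal must be carried in open form next to the C3 carbinol. The ring closure must set C6 and C7 under control of three remote centres (C3, C8, C10) with no way to correct the outcome. C3 must be set in an open chain beside a Z olefin. In the chosen plan C6 and C7 are set on small fragments by a catalyst, the Z olefin stays in a ring, and the ring-closing bond creates only a centre that is reset. The step count is similar.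

Alternative 2: cut C1=C2 by ring-closing metathesis of diene A2. Both olefins are hindered (one on a tertiary carbinol, one on a bis-allylic carbinol), and ten-membered ring closure by metathesis gives no control of E/Z geometry. The exocyclic methylene and oligomerisation compete. In the chosen plan the E geometry is set in a four-carbon building block and is transferred with retention.

Alternative 3: cut C1=C2 through a sulfur atom, by Ramberg–Bäcklund contraction of the eleven-membered sulfone A3 (sulfur deletion after an easy thioether ring closure). The strongly basic conditions exclude the lactone and the angelate, which would then have to be built afterwards with extra protecting-group steps. The α-sulfonyl carbanions are flanked by oxygenated C3 and C10 and can eliminate alkoxide. The E geometry of a ten-membered olefin from this reaction is not assured. The chosen plan keeps the angelate from the fragment stage and needs one silyl group in all.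

Key step: step 9

## Steps

Step 1
Reactants: 1 but-3-yn-2-one
Product: 3 (E)-4-iodobut-3-en-2-one, via (Z)-4-iodobut-3-en-2-one 2 (not isolated)
Conditions: NaI, AcOH, 23 °C; then I2 (cat.), CH2Cl2, visible light, 23 °C
Reagents that add atoms: sodium iodide, [Na+].[I-]
Why: Conjugate hydroiodination of the ynone (anti addition gives the Z iodide 2), then iodine-mediated equilibration to the more stable E isomer; the E geometry of C1=C2 is fixed here and carried unchanged to the ring closure.

Step 2
Reactants: 3 (E)-4-iodobut-3-en-2-one; 4 2-allyl-4,4,5,5-tetramethyl-1,3,2-dioxaborolane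
Product: 5 (1E,3R)-1-iodo-3-methylhexa-1,5-dien-3-ol
Conditions: CuF2·2H2O (3 mol %), iPr-DuPHOS (6 mol %, enantiomer chosen for the C10 configuration), La(OiPr)3 (4.5 mol %), DMF, −40 °C; aq. NH4Cl
Reagents that add atoms: none
Why: Catalytic enantioselective allylboration of a methyl ketone: an allylcopper species formed from 4 adds 1,2 to the enone carbonyl inside the chiral bisphosphine pocket, so C10 is set by the ligand (allyl on the Re face gives 3R; the ligand enantiomer with this facial sense is assigned by a test reaction).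

Step 3
Reactants: 5 (1E,3R)-1-iodo-3-methylhexa-1,5-dien-3-ol
Product: 6 triethyl{[(1E,3R)-1-iodo-3-methylhexa-1,5-dien-3-yl]oxy}silane
Conditions: Et3SiOTf, 2,6-lutidine, CH2Cl2, −78 → 0 °C
Reagents that add atoms: triethylsilyl trifluoromethanesulfonate, CC[Si](CC)(CC)OS(=O)(=O)C(F)(F)F
Why: Silylation of the tertiary alcohol with the silyl triflate; the TES ether masks O10 during the organozinc and hydride steps and is later removed by fluoride without touching the esters.

Step 4
Reactants: 6 triethyl{[(1E,3R)-1-iodo-3-methylhexa-1,5-dien-3-yl]oxy}silane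
Product: 7 (3R,4E)-5-iodo-3-methyl-3-[(triethylsilyl)oxy]pent-4-enal
Conditions: OsO4 (2 mol %), NaIO4, 2,6-lutidine, dioxane–H2O (3:1), 23 °C
Reagents that add atoms: sodium periodate (oxygen relayed through OsO4), [Na+].[O-]I(=O)(=O)=O
Why: Lemieux–Johnson cleavage; the terminal monosubstituted olefin is dihydroxylated much faster than the electron-poor iodoalkene, and periodate cleaves the diol to the aldehyde that becomes C8.

Step 5
Reactants: 7 (3R,4E)-5-iodo-3-methyl-3-[(triethylsilyl)oxy]pent-4-enal; 8 3,3-diethoxyprop-1-yne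
Product: 11 (2E,4R,6R,7E)-1,1-diethoxy-8-iodo-6-methyl-6-[(triethylsilyl)oxy]octa-2,7-dien-4-ol, via alkenylborane 9 (not isolated), via alkenylzinc 10 (not isolated)
Conditions: 8, Cy2BH, toluene, 0 → 23 °C; Me2Zn, −78 °C; (−)-MIB (4 mol %); then 7, −10 °C; aq. NH4Cl
Reagents that add atoms: none
Why: Syn hydroboration of 8 gives the E-alkenylborane 9, boron-to-zinc exchange gives 10, and the amino-alcohol-ligated zinc species transfers the alkenyl group to one face of the aldehyde (catalytic asymmetric alkenylzinc addition); C8 is therefore set by the ligand and not by C10, and the (−)-ligand is expected to give 4R as with simple aldehydes.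

Step 6
Reactants: 11 (2E,4R,6R,7E)-1,1-diethoxy-8-iodo-6-methyl-6-[(triethylsilyl)oxy]octa-2,7-dien-4-ol; 12 angelic acid
Product: 14 (2E,4R,6R,7E)-1,1-diethoxy-8-iodo-6-methyl-6-[(triethylsilyl)oxy]octa-2,7-dien-4-yl (2Z)-2-methylbut-2-enoate, via mixed anhydride 13 (not isolated)
Conditions: 12, 2,4,6-Cl3C6H2COCl, Et3N, toluene, 23 °C; then 11, 75 °C
Reagents that add atoms: none
Why: Yamaguchi-type esterification through the mixed anhydride 13 without a nucleophilic amine catalyst, the protocol that avoids angelate-to-tiglate isomerisation; O8 is the only free hydroxyl.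

Step 7
Reactants: 14 (2E,4R,6R,7E)-1,1-diethoxy-8-iodo-6-methyl-6-[(triethylsilyl)oxy]octa-2,7-dien-4-yl (2Z)-2-methylbut-2-enoate
Product: 15 (2E,4R,6R,7E)-8-iodo-6-methyl-1-oxo-6-[(triethylsilyl)oxy]octa-2,7-dien-4-yl (2Z)-2-methylbut-2-enoate
Conditions: PPTS (10 mol %), acetone–H2O (10:1), 23 °C
Reagents that add atoms: water, O
Why: Acid-catalysed hydrolysis of an allylic acetal, which is much faster than cleavage of the tertiary TES ether or of the esters; it gives the E-enal needed for iminium activation.

Step 8
Reactants: 16 3-methylfuran-2(5H)-one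
Product: 17 trimethyl[(3-methylfuran-2-yl)oxy]silane
Conditions: Me3SiOTf, Et3N, CH2Cl2, 0 °C
Reagents that add atoms: trimethylsilyl trifluoromethanesulfonate, C[Si](C)(C)OS(=O)(=O)C(F)(F)F
Why: O-silylation of the dienolate of the butenolide gives the aromatic 2-silyloxyfuran, the flat form of C3–C6 and O6.

Step 9
Reactants: 15 (2E,4R,6R,7E)-8-iodo-6-methyl-1-oxo-6-[(triethylsilyl)oxy]octa-2,7-dien-4-yl (2Z)-2-methylbut-2-enoate; 17 trimethyl[(3-methylfuran-2-yl)oxy]silane
Product: 18 (3R,4R,6R,7E)-8-iodo-6-methyl-3-[(2S)-4-methyl-5-oxo-2,5-dihydrofuran-2-yl]-1-oxo-6-[(triethylsilyl)oxy]oct-7-en-4-yl (2Z)-2-methylbut-2-enoate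
Conditions: (2R,5R)-5-benzyl-2-tert-butyl-3-methylimidazolidin-4-one (20 mol %), 2,4-dinitrobenzoic acid (20 mol %), CH2Cl2–H2O, −70 °C
Reagents that add atoms: water, O
Why: The amine salt condenses with enal 15 to an E-configured iminium ion, which activates C7 and shuts off 1,2-addition. Silyloxyfuran 17 attacks C7 with its C5 (C6 of the target, the γ-position) in an open Mukaiyama–Michael transition state; loss of the silyl group to water gives the butenolide, and hydrolysis of the enamine releases the catalyst and aldehyde 18. The closest known reaction type is the imidazolidinone-catalysed Mukaiyama–Michael addition of 2-silyloxyfurans to β-substituted enals. No ring is closed: the aromatic furan ring is dearomatised to the 2(5H)-furanone ring that supplies C3–C6 and O6, and this ring fixes the Z geometry of C4=C5. C7 is controlled by the catalyst, whose benzyl group shields one face of the iminium ion so that the furan adds to the Re face of C7 (7R). C6 is controlled by the relative topicity of the open transition state, which depends on silyl group, acid co-catalyst and solvent; the combination that gives the unlike (6S,7R) pair is to be used. The step needs γ- over α-attack of the furan (inherent in 2-silyloxyfurans), 1,4- over 1,2-addition (secured by iminium activation) and catalyst control over the resident C8 centre (expected to dominate). The low temperature suppresses γ-deprotonation of the iminium ion, which would endanger C8.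

Step 10
Reactants: 18 (3R,4R,6R,7E)-8-iodo-6-methyl-3-[(2S)-4-methyl-5-oxo-2,5-dihydrofuran-2-yl]-1-oxo-6-[(triethylsilyl)oxy]oct-7-en-4-yl (2Z)-2-methylbut-2-enoate
Product: 20 (3R,4R,6R,7E)-8-iodo-6-methyl-2-methylidene-3-[(2S)-4-methyl-5-oxo-2,5-dihydrofuran-2-yl]-1-oxo-6-[(triethylsilyl)oxy]oct-7-en-4-yl (2Z)-2-methylbut-2-enoate, via Mannich base 19 (not isolated)
Conditions: CH2=NMe2+ I−, Et3N, CH2Cl2, 23 °C
Reagents that add atoms: N,N-dimethylmethyleneiminium iodide, C=[N+](C)C.[I-]
Why: Mannich reaction at the only α-carbon of the aldehyde (C11), then β-elimination of dimethylamine from 19, gives the 2-substituted acrolein and so introduces C13; the weak tertiary amine base should leave C6 and C7 untouched.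

Step 11
Reactants: 20 (3R,4R,6R,7E)-8-iodo-6-methyl-2-methylidene-3-[(2S)-4-methyl-5-oxo-2,5-dihydrofuran-2-yl]-1-oxo-6-[(triethylsilyl)oxy]oct-7-en-4-yl (2Z)-2-methylbut-2-enoate
Product: 21 (3R,4R,6R,7E)-8-iodo-6-methyl-2-methylidene-4-{[(2Z)-2-methylbut-2-enoyl]oxy}-3-[(2S)-4-methyl-5-oxo-2,5-dihydrofuran-2-yl]-6-[(triethylsilyl)oxy]oct-7-enoic acid
Conditions: NaClO2, NaH2PO4, 2-methylbut-2-ene, t-BuOH–H2O, 0 → 23 °C
Reagents that add atoms: sodium chlorite, [Na+].[O-]Cl=O
Why: Pinnick oxidation; chlorite oxidises only the aldehyde and the scavenger removes hypochlorite, so the olefins, the iodoalkene and C7 are untouched; the carboxylic acid is the form in which C12 survives the hydride step.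

Step 12
Reactants: 21 (3R,4R,6R,7E)-8-iodo-6-methyl-2-methylidene-4-{[(2Z)-2-methylbut-2-enoyl]oxy}-3-[(2S)-4-methyl-5-oxo-2,5-dihydrofuran-2-yl]-6-[(triethylsilyl)oxy]oct-7-enoic acid
Product: 24 (1R,3R,4E)-1-[(2S,3R)-2-[(1Z)-3-hydroxy-2-methylprop-1-en-1-yl]-4-methylidene-5-oxooxolan-3-yl]-5-iodo-3-methyl-3-[(triethylsilyl)oxy]pent-4-en-1-yl (2Z)-2-methylbut-2-enoate, via lactol acid 22 (not isolated), via diol acid 23 (not isolated)
Conditions: iBu2AlH (3.2 equiv), CH2Cl2, −78 °C; MeOH; NaBH4, CeCl3·7H2O, MeOH, −40 → 0 °C; aq. citric acid; PPTS (cat.), CH2Cl2, 23 °C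
Reagents that add atoms: none
Why: The first equivalent of hydride deprotonates the acid, and the carboxylate is inert at −78 °C; the conjugated lactone is reduced to lactol 22 faster than the hindered acyclic angelate (lactone-to-lactol reduction in the presence of an ester), and borohydride with CeCl3 reduces the open hydroxy-enal form 1,2 to the Z-diol 23. On acidification the γ-hydroxy acid closes to the α-methylene-γ-butyrolactone on O6, since O8 is blocked as the angelate and the C3 hydroxyl could only form an eight-membered ring.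

Step 13
Reactants: 24 (1R,3R,4E)-1-[(2S,3R)-2-[(1Z)-3-hydroxy-2-methylprop-1-en-1-yl]-4-methylidene-5-oxooxolan-3-yl]-5-iodo-3-methyl-3-[(triethylsilyl)oxy]pent-4-en-1-yl (2Z)-2-methylbut-2-enoate
Product: 25 (1R,3R,4E)-5-iodo-3-methyl-1-[(2S,3R)-2-[(1Z)-2-methyl-3-oxoprop-1-en-1-yl]-4-methylidene-5-oxooxolan-3-yl]-3-[(triethylsilyl)oxy]pent-4-en-1-yl (2Z)-2-methylbut-2-enoate
Conditions: MnO2, CH2Cl2, 23 °C
Reagents that add atoms: none
Why: Chemoselective oxidation of the primary allylic alcohol with MnO2, which keeps the Z geometry; the Z-enal is formed only now, with O6 tied up in the lactone so that neither a lactol nor a furan can form.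

Step 14
Reactants: 25 (1R,3R,4E)-5-iodo-3-methyl-1-[(2S,3R)-2-[(1Z)-2-methyl-3-oxoprop-1-en-1-yl]-4-methylidene-5-oxooxolan-3-yl]-3-[(triethylsilyl)oxy]pent-4-en-1-yl (2Z)-2-methylbut-2-enoate
Product: 26 (1E,4Z,6S,7R,8R,10R)-8-angeloyloxy-3-hydroxy-10-(triethylsilyloxy)germacra-1,4,11(13)-trien-12,6-olide (both C3 epimers)
Conditions: CrCl2 (8 equiv), NiCl2 (2 mol % of Cr), DMSO–THF, 2 mM, 23 °C; aq. work-up
Reagents that add atoms: none
Why: Nozaki–Hiyama–Kishi ring closure: zerovalent nickel inserts into the C–I bond, transmetalation gives an alkenyl species of trivalent chromium with retention of the E geometry, and this adds to the aldehyde under high dilution to close the ten-membered ring at C2–C3; esters, lactone and silyl ether are tolerated, and the configuration at C3 is not required at this stage.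

Step 15
Reactants: 26 (1E,4Z,6S,7R,8R,10R)-8-angeloyloxy-3-hydroxy-10-(triethylsilyloxy)germacra-1,4,11(13)-trien-12,6-olide (both C3 epimers)
Product: 27 (1E,4Z,6S,7R,8R,10R)-8-angeloyloxy-3-oxo-10-(triethylsilyloxy)germacra-1,4,11(13)-trien-12,6-olide
Conditions: MnO2, CH2Cl2, 23 °C
Reagents that add atoms: none
Why: MnO2 oxidation of the bis-allylic alcohol; both C3 epimers from the ring closure converge on the one cross-conjugated dienone.

Step 16
Reactants: 27 (1E,4Z,6S,7R,8R,10R)-8-angeloyloxy-3-oxo-10-(triethylsilyloxy)germacra-1,4,11(13)-trien-12,6-olide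
Product: 28 (1E,4Z,6S,7R,8R,10R)-8-angeloyloxy-10-hydroxy-3-oxogermacra-1,4,11(13)-trien-12,6-olide
Conditions: HF·pyridine, pyridine, THF, 0 → 23 °C
Reagents that add atoms: none
Why: Fluoride cleavage of the tertiary TES ether under buffered conditions, placed before the acid-sensitive bis-allylic alcohol exists; the E geometry of C1=C2 prevents hemiketal formation between O10 and C3.

Step 17
Reactants: 28 (1E,4Z,6S,7R,8R,10R)-8-angeloyloxy-10-hydroxy-3-oxogermacra-1,4,11(13)-trien-12,6-olide
Product: 29 (1E,3S,4Z,6S,7R,8R,10R)-8-angeloyloxy-3,10-dihydroxygermacra-1,4,11(13)-trien-12,6-olide (target)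
Conditions: NaBH4, CeCl3·7H2O, MeOH, −78 °C
Reagents that add atoms: none
Why: Luche reduction; CeCl3 makes borohydride a 1,2-selective reductant that spares the α-methylene lactone and the angelate, and hydride should add to the outer face of the dienone held by the ring (macrocyclic control by the cis-fused lactone and the C4 methyl), which is expected to give 3S.

## Compound list

1 | but-3-yn-2-one | CC(=O)C#C | starting material
2 | (Z)-4-iodobut-3-en-2-one | CC(=O)/C=C\I | intermediate
3 | (E)-4-iodobut-3-en-2-one | CC(=O)/C=C/I | intermediate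
4 | 2-allyl-4,4,5,5-tetramethyl-1,3,2-dioxaborolane (allylboronic acid pinacol ester) | C=CCB1OC(C)(C)C(C)(C)O1 | starting material
5 | (1E,3R)-1-iodo-3-methylhexa-1,5-dien-3-ol | C=CC[C@@](C)(O)/C=C/I | intermediate
6 | triethyl{[(1E,3R)-1-iodo-3-methylhexa-1,5-dien-3-yl]oxy}silane | C=CC[C@@](C)(O[Si](CC)(CC)CC)/C=C/I | intermediate
7 | (3R,4E)-5-iodo-3-methyl-3-[(triethylsilyl)oxy]pent-4-enal | O=CC[C@@](C)(O[Si](CC)(CC)CC)/C=C/I | intermediate
8 | 3,3-diethoxyprop-1-yne | C#CC(OCC)OCC | starting material
9 | dicyclohexyl[(1E)-3,3-diethoxyprop-1-en-1-yl]borane | CCOC(OCC)/C=C/B(C1CCCCC1)C1CCCCC1 | intermediate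
10 | [(1E)-3,3-diethoxyprop-1-en-1-yl](methyl)zinc | CCOC(OCC)/C=C/[Zn]C | intermediate
11 | (2E,4R,6R,7E)-1,1-diethoxy-8-iodo-6-methyl-6-[(triethylsilyl)oxy]octa-2,7-dien-4-ol | CCOC(OCC)/C=C/[C@H](O)C[C@@](C)(O[Si](CC)(CC)CC)/C=C/I | intermediate
12 | angelic acid, (2Z)-2-methylbut-2-enoic acid | C/C=C(/C)C(=O)O | starting material
13 | (2Z)-2-methylbut-2-enoic 2,4,6-trichlorobenzoic anhydride | C/C=C(/C)C(=O)OC(=O)c1c(Cl)cc(Cl)cc1Cl | intermediate
14 | (2E,4R,6R,7E)-1,1-diethoxy-8-iodo-6-methyl-6-[(triethylsilyl)oxy]octa-2,7-dien-4-yl (2Z)-2-methylbut-2-enoate | CCOC(OCC)/C=C/[C@H](OC(=O)/C(C)=C\C)C[C@@](C)(O[Si](CC)(CC)CC)/C=C/I | intermediate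
15 | (2E,4R,6R,7E)-8-iodo-6-methyl-1-oxo-6-[(triethylsilyl)oxy]octa-2,7-dien-4-yl (2Z)-2-methylbut-2-enoate | O=C/C=C/[C@H](OC(=O)/C(C)=C\C)C[C@@](C)(O[Si](CC)(CC)CC)/C=C/I | intermediate
16 | 3-methylfuran-2(5H)-one | CC1=CCOC1=O | starting material
17 | trimethyl[(3-methylfuran-2-yl)oxy]silane | Cc1ccoc1O[Si](C)(C)C | intermediate
18 | (3R,4R,6R,7E)-8-iodo-6-methyl-3-[(2S)-4-methyl-5-oxo-2,5-dihydrofuran-2-yl]-1-oxo-6-[(triethylsilyl)oxy]oct-7-en-4-yl (2Z)-2-methylbut-2-enoate | O=CC[C@@H]([C@H]1OC(=O)C(C)=C1)[C@H](OC(=O)/C(C)=C\C)C[C@@](C)(O[Si](CC)(CC)CC)/C=C/I | intermediate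
19 | Mannich base: aldehyde 18 carrying a (dimethylamino)methyl group on C11 (C11 epimers) | O=CC(CN(C)C)[C@@H]([C@H]1OC(=O)C(C)=C1)[C@H](OC(=O)/C(C)=C\C)C[C@@](C)(O[Si](CC)(CC)CC)/C=C/I | intermediate
20 | (3R,4R,6R,7E)-8-iodo-6-methyl-2-methylidene-3-[(2S)-4-methyl-5-oxo-2,5-dihydrofuran-2-yl]-1-oxo-6-[(triethylsilyl)oxy]oct-7-en-4-yl (2Z)-2-methylbut-2-enoate | O=CC(=C)[C@@H]([C@H]1OC(=O)C(C)=C1)[C@H](OC(=O)/C(C)=C\C)C[C@@](C)(O[Si](CC)(CC)CC)/C=C/I | intermediate
21 | (3R,4R,6R,7E)-8-iodo-6-methyl-2-methylidene-4-{[(2Z)-2-methylbut-2-enoyl]oxy}-3-[(2S)-4-methyl-5-oxo-2,5-dihydrofuran-2-yl]-6-[(triethylsilyl)oxy]oct-7-enoic acid | OC(=O)C(=C)[C@@H]([C@H]1OC(=O)C(C)=C1)[C@H](OC(=O)/C(C)=C\C)C[C@@](C)(O[Si](CC)(CC)CC)/C=C/I | intermediate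
22 | lactol acid: acid 21 with the butenolide carbonyl (C3) reduced to the cyclic hemiacetal (anomers) | OC(=O)C(=C)[C@@H]([C@H]1OC(O)C(C)=C1)[C@H](OC(=O)/C(C)=C\C)C[C@@](C)(O[Si](CC)(CC)CC)/C=C/I | intermediate
23 | diol acid: open (4Z)-3,6-diol form of 22 (primary alcohol at C3, secondary alcohol at C6, free acid at C12) | OC(=O)C(=C)[C@@H]([C@@H](O)/C=C(/C)CO)[C@H](OC(=O)/C(C)=C\C)C[C@@](C)(O[Si](CC)(CC)CC)/C=C/I | intermediate
24 | (1R,3R,4E)-1-[(2S,3R)-2-[(1Z)-3-hydroxy-2-methylprop-1-en-1-yl]-4-methylidene-5-oxooxolan-3-yl]-5-iodo-3-methyl-3-[(triethylsilyl)oxy]pent-4-en-1-yl (2Z)-2-methylbut-2-enoate | C=C1C(=O)O[C@@H](/C=C(/C)CO)[C@H]1[C@H](OC(=O)/C(C)=C\C)C[C@@](C)(O[Si](CC)(CC)CC)/C=C/I | intermediate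
25 | (1R,3R,4E)-5-iodo-3-methyl-1-[(2S,3R)-2-[(1Z)-2-methyl-3-oxoprop-1-en-1-yl]-4-methylidene-5-oxooxolan-3-yl]-3-[(triethylsilyl)oxy]pent-4-en-1-yl (2Z)-2-methylbut-2-enoate | C=C1C(=O)O[C@@H](/C=C(/C)C=O)[C@H]1[C@H](OC(=O)/C(C)=C\C)C[C@@](C)(O[Si](CC)(CC)CC)/C=C/I | intermediate
26 | (1E,4Z,6S,7R,8R,10R)-8-angeloyloxy-3-hydroxy-10-(triethylsilyloxy)germacra-1,4,11(13)-trien-12,6-olide, both C3 epimers | C=C1C(=O)O[C@H]2/C=C(/C)C(O)/C=C/[C@](C)(O[Si](CC)(CC)CC)C[C@@H](OC(=O)/C(C)=C\C)[C@@H]12 | intermediate
27 | (1E,4Z,6S,7R,8R,10R)-8-angeloyloxy-3-oxo-10-(triethylsilyloxy)germacra-1,4,11(13)-trien-12,6-olide | C=C1C(=O)O[C@H]2/C=C(/C)C(=O)/C=C/[C@](C)(O[Si](CC)(CC)CC)C[C@@H](OC(=O)/C(C)=C\C)[C@@H]12 | intermediate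
28 | (1E,4Z,6S,7R,8R,10R)-8-angeloyloxy-10-hydroxy-3-oxogermacra-1,4,11(13)-trien-12,6-olide | C=C1C(=O)O[C@H]2/C=C(/C)C(=O)/C=C/[C@](C)(O)C[C@@H](OC(=O)/C(C)=C\C)[C@@H]12 | intermediate
29 | (1E,3S,4Z,6S,7R,8R,10R)-8-angeloyloxy-3,10-dihydroxygermacra-1,4,11(13)-trien-12,6-olide (CNP0262559.7) | C=C1C(=O)O[C@H]2/C=C(/C)[C@@H](O)/C=C/[C@](C)(O)C[C@@H](OC(=O)/C(C)=C\C)[C@@H]12 | target

## Step count and least certain steps

Total step count: 17 (steps 1–7 for the enal, step 8 for the furan, steps 9–17 after the coupling). Longest linear sequence: 16 steps (steps 1–7 and 9–17).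

**Step 9 (key step).** The most likely failure is poor control of the relative topicity at C6 (the open transition state may give both C6 epimers) or a mismatched interplay of the catalyst with the resident 8-acyloxy group. The γ-branched, γ-oxygenated enal may also react slowly, and γ-deprotonation of the iminium ion would erode C8. The fallback forms the same C6–C7 bond by a Barbier allylation and sets out from 14. Oxidative cleavage of the C7=C11 olefin of 14 (OsO4, NaIO4) gives the α-acyloxy aldehyde F1. A Morita–Baylis–Hillman reaction with methyl acrylate gives the hydroxy ester F2, and bromination with allylic transposition (N-bromosuccinimide, Me2S) gives the (Z)-2-(bromomethyl)enoate F3. Commercial 4-methylfuran-2(5H)-one F4 is reduced (iBu2AlH) to the lactol F5, the ring form of the Z-hydroxy-enal. Indium-mediated allylation of F5 with F3 in aqueous THF should give the syn hydroxy ester F6 through a chair transition state, and acid-catalysed lactonisation of F6 leads back to the route at 24.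

**Step 14.** The ten-membered ring closure may lose out to oligomerisation, and the Z-enal may isomerise on the Lewis-acidic chromium salts before it is trapped. The fallback closes the ring as the ketone by an acyl Stille coupling and sets out from 25. Pinnick oxidation gives the Z-enoic acid F7, and iodine–tin exchange (Me3SnSnMe3, Pd(PPh3)4) gives the alkenylstannane acid F8. 1-Chloro-N,N,2-trimethylprop-1-en-1-amine converts F8 into the acid chloride F9. Intramolecular coupling of F9 (Pd2(dba)3, tri(2-furyl)phosphine, high dilution) returns to the route at dienone 27.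

**Step 17.** The facial selectivity of hydride addition to the dienone may be low or may favour the 3R alcohol, since the preferred conformation of the ring is not known in advance. The fallback sets C3 in the C–C bond formation instead and sets out from 25. A Nozaki–Hiyama–Kishi ring closure with a stoichiometric chiral sulfonamide ligand on chromium, followed by separation of the epimers, gives the (3S)-alcohol F10 (the 3R epimer is recycled through 27). Desilylation of F10 with buffered HF·pyridine returns to the route at 29.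

**Step 12.** The hydride may attack the angelate or over-reduce the carboxylate, and the lactol 22 may lose water to a furan before it is reduced. The fallback avoids a hydride at the lactone stage and sets out from 21. Ring opening of the butenolide with the aluminium amide from AlMe3 and N,O-dimethylhydroxylamine hydrochloride gives the hydroxy N-methoxy-N-methylamide acid F11. Lactonisation of O6 onto C12 (2,4,6-trichlorobenzoyl chloride, Et3N) gives the lactone amide F12. Reduction of the amide with Cp2Zr(H)Cl gives the Z-enal and returns to the route at 25.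

**Step 2.** The enantioselectivity with a β-iodo enone may be insufficient, and the alkenyl iodide may be attacked by the copper catalyst. The fallback gives up the enantioselective step and separates diastereomers after the reagent-controlled step 5; it sets out from 3. Allylmagnesium bromide gives the racemic alcohol F13, silylation gives F14, and oxidative cleavage gives the racemic aldehyde F15. Under the conditions of step 5, F15 gives 11 together with its C10 epimer F16. Chromatographic separation returns to the route at 11.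

## Further compounds

F1 | step 9 | (2R,4R,5E)-6-iodo-4-methyl-1-oxo-4-[(triethylsilyl)oxy]hex-5-en-2-yl (2Z)-2-methylbut-2-enoate | I/C=C/[C@](C)(O[Si](CC)(CC)CC)C[C@@H](OC(=O)/C(C)=C\C)C=O
F2 | step 9 | methyl 2-[(2R,4R,5E)-1-hydroxy-6-iodo-4-methyl-2-{[(2Z)-2-methylbut-2-enoyl]oxy}-4-[(triethylsilyl)oxy]hex-5-en-1-yl]prop-2-enoate (C7 epimers) | COC(=O)C(=C)C(O)[C@H](OC(=O)/C(C)=C\C)C[C@@](C)(O[Si](CC)(CC)CC)/C=C/I
F3 | step 9 | methyl (2Z,4R,6R,7E)-2-(bromomethyl)-8-iodo-6-methyl-4-{[(2Z)-2-methylbut-2-enoyl]oxy}-6-[(triethylsilyl)oxy]octa-2,7-dienoate | COC(=O)/C(CBr)=C/[C@H](OC(=O)/C(C)=C\C)C[C@@](C)(O[Si](CC)(CC)CC)/C=C/I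
F4 | step 9 | 4-methylfuran-2(5H)-one | CC1=CC(=O)OC1
F5 | step 9 | 4-methyl-2,5-dihydrofuran-2-ol | CC1=CC(O)OC1
F6 | step 9 | methyl ester of diol acid 23 | COC(=O)C(=C)[C@@H]([C@@H](O)/C=C(/C)CO)[C@H](OC(=O)/C(C)=C\C)C[C@@](C)(O[Si](CC)(CC)CC)/C=C/I
F7 | step 14 | (2Z)-enoic acid from enal 25 (carboxylic acid at C3) | C=C1C(=O)O[C@@H](/C=C(/C)C(=O)O)[C@H]1[C@H](OC(=O)/C(C)=C\C)C[C@@](C)(O[Si](CC)(CC)CC)/C=C/I
F8 | step 14 | acid F7 with the iodine replaced by trimethylstannyl (E) | C=C1C(=O)O[C@@H](/C=C(/C)C(=O)O)[C@H]1[C@H](OC(=O)/C(C)=C\C)C[C@@](C)(O[Si](CC)(CC)CC)/C=C/[Sn](C)(C)C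
F9 | step 14 | acid chloride of F8 | C=C1C(=O)O[C@@H](/C=C(/C)C(Cl)=O)[C@H]1[C@H](OC(=O)/C(C)=C\C)C[C@@](C)(O[Si](CC)(CC)CC)/C=C/[Sn](C)(C)C
F10 | step 17 | (1E,3S,4Z,6S,7R,8R,10R)-8-angeloyloxy-3-hydroxy-10-(triethylsilyloxy)germacra-1,4,11(13)-trien-12,6-olide | C=C1C(=O)O[C@H]2/C=C(/C)[C@@H](O)/C=C/[C@](C)(O[Si](CC)(CC)CC)C[C@@H](OC(=O)/C(C)=C\C)[C@@H]12
F11 | step 12 | acid 21 with the butenolide opened to the (Z)-C6-hydroxy N-methoxy-N-methylamide at C3 | OC(=O)C(=C)[C@@H]([C@@H](O)/C=C(/C)C(=O)N(C)OC)[C@H](OC(=O)/C(C)=C\C)C[C@@](C)(O[Si](CC)(CC)CC)/C=C/I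
F12 | step 12 | α-methylene lactone (O6 on C12) carrying the (Z)-N-methoxy-N-methylamide at C3 | C=C1C(=O)O[C@@H](/C=C(/C)C(=O)N(C)OC)[C@H]1[C@H](OC(=O)/C(C)=C\C)C[C@@](C)(O[Si](CC)(CC)CC)/C=C/I
F13 | step 2 | racemic (1E)-1-iodo-3-methylhexa-1,5-dien-3-ol | C=CCC(C)(O)/C=C/I
F14 | step 2 | racemic triethylsilyl ether of F13 | C=CCC(C)(O[Si](CC)(CC)CC)/C=C/I
F15 | step 2 | racemic (4E)-5-iodo-3-methyl-3-[(triethylsilyl)oxy]pent-4-enal | O=CCC(C)(O[Si](CC)(CC)CC)/C=C/I
F16 | step 2 | (2E,4R,6S,7E)-1,1-diethoxy-8-iodo-6-methyl-6-[(triethylsilyl)oxy]octa-2,7-dien-4-ol (C10 epimer of 11) | CCOC(OCC)/C=C/[C@H](O)C[C@](C)(O[Si](CC)(CC)CC)/C=C/I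
A1 | alternative 1 | acyclic (Z)-2-(bromomethyl)enoate with a (Z)-enal at C6, O3 as tert-butyldimethylsilyl ether, O10 as triethylsilyl ether, O8 as angelate | COC(=O)/C(CBr)=C/[C@H](OC(=O)/C(C)=C\C)C[C@@](C)(O[Si](CC)(CC)CC)/C=C/[C@H](O[Si](C)(C)C(C)(C)C)/C(C)=C\C=O
A2 | alternative 2 | cis-lactone diene with a vinyl group on C3 (secondary carbinol) and a vinyl group on C10 (tertiary carbinol) | C=C1C(=O)O[C@@H](/C=C(/C)[C@@H](O)C=C)[C@H]1[C@H](OC(=O)/C(C)=C\C)C[C@@](C)(O)C=C
A3 | alternative 3 | eleven-membered cyclic sulfone (C1–SO2–C2) with O6/O8 acetonide, O3 and O10 as triethylsilyl ethers and a 3-[(4-methoxybenzyl)oxy]prop-1-en-2-yl group on C7 | CC1(C)O[C@H]2/C=C(/C)[C@@H](O[Si](CC)(CC)CC)CS(=O)(=O)C[C@](C)(O[Si](CC)(CC)CC)C[C@@H](O1)[C@H]2C(=C)COCc1ccc(OC)cc1
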